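## The problem

(−)-Cubebininolide (14) is a trans-3,4-dibenzyl-γ-butyrolactone: with the ring numbered O1–C2(=O)–C3–C4–C5, C3 and C4 each carry a 3,4,5-trimethoxybenzyl group and both centres are R. The skeleton is small, so the task reduces to forming the bonds from C3 and C4 to their benzylic carbons (called C6 on C3 and C7 on C4 here) and fixing two adjacent stereocentres on a flexible chain. C3 lies next to the lactone carbonyl and can be equilibrated to the more stable trans arrangement, so C4 can correct C3, but nothing in the molecule controls C4 and the absolute configuration must come from outside. Apart from the oxidation level of C2 against C5 the molecule has a twofold axis, being a masked (2R,3R)-2,3-dibenzylsuccinic acid derivative whose two carboxyl carbons are equivalent. The six aryl methyl ethers make both rings electron-rich, so strong electrophiles, ether-cleaving Lewis acids and unselective oxidants must be avoided. Strong base must not act late in the route on a carbonyl compound with an acidic C3–H, since epimerisation there leads into the meso series. The feature that makes the key step possible is that C6 and C7 stand 1,4 to each other across the C3–C4 bond: a sulfur atom between them gives a thiolane S–C6–C3–C4–C7 whose C3–C4 unit with its two carboxyl carbons is a fumarate and whose C6–S–C7 unit is a thiocarbonyl ylide. Both C–S bonds of that ring are benzylic, so the sulfur can be removed again by hydrogenolysis.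

## Retrosynthesis

**Lactone 14 to diol 12.** No skeletal bond is cut. The acyl C2–O1 bond is opened and C2 is taken back to the alcohol level, which gives the twofold-symmetric (2R,3R)-diol 12. The neighbouring option, a diacid closed to an anhydride and then reduced, needs hydrolysis of hindered esters in hot base and puts the α-centres at risk, so the diol is preferred. Diol 12 has no regiochemical question left, because its two hydroxymethyl groups are homotopic. The forward reaction must oxidise one primary alcohol through lactol 13 to the lactone without touching the aryl rings.

**Diol 12 to diester 11.** The two C–O bonds of the primary alcohols are traced back to carboxyl groups, here the dimenthyl ester 11. This keeps the chiral auxiliary in the molecule until the stereocentres are secure and removes it in the same operation that sets the oxidation level. The forward reaction is a plain hydride reduction that must not epimerise C2 or C3 of the succinate.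

**Diester 11 to thiolane 10.** Two benzylic C–H bonds are replaced by C–S bonds to one sulfur atom, which ties the benzylic carbons into thiolane 10. This adds a ring but makes the two benzylic C–C bonds accessible to one cycloaddition. The two extra stereocentres next to sulfur are of no concern because they vanish on desulfurisation. The forward reaction must cleave both C–S bonds reductively and leave C3 and C4 untouched.

**Thiolane 10 to sulfoxide 5 and fumarate 8, through ylide 9.** The bonds C6–C3 and C7–C4 (C2–C3 and C4–C5 of the thiolane) are cut together in a retro-[3+2] step. Against stepwise alkylation of a succinate, this cut forms both benzylic bonds at once and fixes the trans relation by stereospecificity, not by a dl/meso selection. The precursors are far simpler: an achiral, symmetric sulfoxide 5 that releases the 1,3-diaryl thiocarbonyl ylide 9, and the fumarate 8, which carries the only stereochemical information. The forward reaction must release the ylide cleanly, add it to the alkene faster than it can close to a thiirane, and select one face of the fumarate.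

**Sulfoxide 5 to benzyl chloride 1.** The S–O bond is removed (sulfide 4), then both C–Si bonds (via monosilyl sulfide 3 to dibenzyl sulfide 2), then both C–S bonds, which leads to two molecules of chloride 1 and a sulfide source. Each cut removes heteroatom decoration only; the aryl building block is one cheap compound used twice. The forward sequence must place exactly one silyl group on each benzylic carbon and stop the oxidation at the sulfoxide.

**Fumarate 8 to fumaryl chloride 6 and menthol 7.** Two ester C–O bonds are cut, which leads to one molecule of 6 and two molecules of 7. The forward reaction is a simple double acylation that keeps the E geometry.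

## Roads not taken

Alternative 1: double methyl C–H arylation.
- Cut: both aryl–CH2 bonds. The target is read as a 2,3-dimethylsuccinic acid derivative whose methyl groups each lack an aryl ring.
- Forward key step: the enantiopure (2R,3R)-2,3-dimethylbutanediamide A1, with an N-[2-(methylsulfanyl)phenyl] directing group on each nitrogen, is coupled with two equivalents of 5-iodo-1,2,3-trimethoxybenzene A2 under the catalyst Pd(OAc)2 A4 and the iodide scavenger AgOAc A5. The product is the bis-benzyl diamide A3.
- Merits: both stereocentres are bought, not made, so there is no facial selectivity to establish. The directing group is selective for primary C–H bonds, and electron-rich aryl iodides are good partners.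
- Weak points:
  - Two palladacycles must form in turn on one small molecule that carries two bidentate directing groups, which can bind divalent palladium jointly and slow turnover. Mixtures of mono- and diarylated material are likely.
  - The stereocentres lie α to amide carbonyls and are exposed to carboxylate base above 100 °C.
  - The two secondary anilides of A3 are robust. Removing them needs N-activation and forcing cleavage before 12 or 14 can be reached, which adds steps and again endangers the α-centres.
  - The parent diacid of A1 is a resolved, costly material, not a true chiral-pool compound, and the silver salt A5 is used stoichiometrically.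
- Comparison: this road is better than the chosen plan in stereochemical certainty, and its key reaction type is established. The chosen plan offers achiral commodity starting materials, a recoverable auxiliary and control groups (esters) that leave by simple hydride reduction. Its relative configuration is fixed by a stereospecific cycloaddition and is never exposed to hot base.

Alternative 2: opening of a cyclopropane-fused lactone.
- Cut: the aryl–CH2 bond on the C4 side and the C3–CH2 bond on the C3 side. The lactone ring is present from the start.
- Forward key step: the bicyclic lactone A6, a doubly activated cyclopropane, is opened at its ring CH2 by the aryl Grignard reagent A7 with catalytic CuI A10. The released C3 enolate is benzylated with bromide A8 to give the lactone ester A9. A Krapcho dealkoxycarbonylation then leads to 14, with C3 settling trans to C4.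
- Merits: the route is very short, about three operations from A6. C4 comes from an enantiopure building block and is never at risk, the trans relation is thermodynamic, and each bond formation has close analogy in this lactone class.
- Weak points: the same aryl group must be supplied as two different reagents, A7 and A8. The final protonation at C3 is kinetic and may need a separate base equilibration. The optical purity of 14 can be no better than that of A6.
- Comparison: on step count and precedent this road is stronger than the chosen plan, and that is conceded. The chosen plan uses the hidden twofold symmetry: one aryl building block, both benzylic bonds and the relative configuration in one event. It passes through the symmetric compounds 11 and 12, which serve the whole dibenzylbutane family. It would also establish a new auxiliary-controlled thiocarbonyl ylide cycloaddition, a methodological return this alternative does not give.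

Alternative 3: syn bis(methoxycarbonylation) of a symmetric alkene.
- Cut: the C2–C3 and C4–C5 bonds, that is, both carboxyl carbons are removed from the backbone, leaving the E-alkene A11.
- Forward key step: A11, two molecules of carbon monoxide A12 and two of methanol A13 combine under Pd(O2CCF3)2 A15, a chiral bis(oxazoline) ligand and the oxidant 1,4-benzoquinone A16. Syn addition across the E double bond gives the (2R,3R)-dimethyl succinate A14, which hydride would reduce to 12.
- Merits: it is catalytic and enantioselective, uses no auxiliary, and is the shortest access to the symmetric succinate. The relative configuration is fixed by syn stereospecificity, just as the cycloaddition fixes it in the chosen plan.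
- Weak points:
  - Oxidative bis(alkoxycarbonylation) is at its best with terminal alkenes. A11 is an internal alkene flanked by two CH2 groups that are both allylic and benzylic, so β-hydride elimination from the alkylpalladium intermediate and migration of the double bond into conjugation should compete.
  - The two faces of A11 differ only through remote groups, so high enantioselectivity cannot be assumed.
  - A shortfall gives enantiomers with no handle for separation.
- Comparison: both key steps go beyond precedent, and this road is shorter and catalytic. The chosen plan has one advantage: imperfect induction gives diastereomers, which the menthyl esters make separable at 11.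

Key step: step 5

Remark: the facial sense of induction by menthyl esters in an uncatalysed dipolar cycloaddition cannot be fixed on paper. The route is written for the (3R,4R) adduct, and 7 is defined as the menthol enantiomer that gives it as the major isomer.

## Route

Step 1
Reactants: 1 3,4,5-trimethoxybenzyl chloride
Product: 2 bis(3,4,5-trimethoxybenzyl) sulfide
Conditions: Na2S·9H2O (1 equiv per 2 equiv of 1), EtOH–H2O, reflux
Reagents that add atoms: sodium sulfide, [Na+].[Na+].[S-2]; 3,4,5-trimethoxybenzyl chloride as the second molecule of 1, COc1cc(CCl)cc(OC)c1OC
Why: Double SN2 thioether synthesis in which two molecules of 1 are joined by one sulfide ion; a primary benzylic chloride is an ideal electrophile for sulfide and then for the intermediate thiolate, and nothing else in 1 reacts.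

Step 2
Reactants: 2 bis(3,4,5-trimethoxybenzyl) sulfide
Product: 4 bis[(3,4,5-trimethoxyphenyl)(trimethylsilyl)methyl] sulfide (diastereomer mixture), via monosilyl sulfide 3 (not isolated)
Conditions: LiTMP (lithium 2,2,6,6-tetramethylpiperidide, 2.5 equiv), Me3SiCl (3 equiv, present from the start), THF, −78 → −40 °C
Reagents that add atoms: chlorotrimethylsilane, C[Si](C)(C)Cl
Why: α-Lithiation of a benzyl sulfide with internal silyl quench, one molecule of Me3SiCl being taken up in each of the two silylations; each carbanion is silylated as it forms, which forestalls the [1,2]-thio-Wittig shift, and the bulky amide should take the second proton from the open CH2 of 3 and not from its crowded silylated methine. The two new stereocentres form without control and need none, since they disappear in ylide 9.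

Step 3
Reactants: 4 bis[(3,4,5-trimethoxyphenyl)(trimethylsilyl)methyl] sulfide
Product: 5 bis[(3,4,5-trimethoxyphenyl)(trimethylsilyl)methyl] sulfoxide (stereoisomer mixture)
Conditions: mCPBA (1.0 equiv), CH2Cl2, −78 °C; cold aq. NaHCO3 wash; concentrated below 0 °C and used at once
Reagents that add atoms: meta-chloroperbenzoic acid (mCPBA), O=C(OO)c1cccc(Cl)c1
Why: Electrophilic oxygen transfer to a dialkyl sulfide; one equivalent at −78 °C should stop at the sulfoxide and leave the electron-rich rings alone. Work-up is kept cold because α-silyl sulfoxides undergo the sila-Pummerer shift on warming; the stereogenic sulfur is irrelevant.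

Step 4
Reactants: 6 fumaryl chloride; 7 menthol, with the enantiomer chosen for (3R,4R)-10
Product: 8 dimenthyl fumarate
Conditions: 7 (2.1 equiv), Et3N (2.2 equiv), DMAP (cat.), CH2Cl2, 0 °C → rt
Reagents that add atoms: menthol as the second molecule of 7, CC(C)C1CCC(C)CC1O
Why: Double acylation of a secondary alcohol by a diacid chloride under nucleophilic catalysis, one molecule of 7 on each acyl chloride group of 6; the E geometry and the stereocentres of both menthyl groups are untouched.

Step 5
Reactants: 5 bis[(3,4,5-trimethoxyphenyl)(trimethylsilyl)methyl] sulfoxide; 8 dimenthyl fumarate
Product: 10 dimenthyl (3R,4R)-2,5-bis(3,4,5-trimethoxyphenyl)thiolane-3,4-dicarboxylate (mixture at C2 and C5), via thiocarbonyl ylide 9 (not isolated)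
Conditions: 8 (2 equiv), toluene–DMPU, 60–80 °C, slow addition of cold 5
Reagents that add atoms: none
Why: Proposed new method: on warming, one Me3Si group of 5 shifts from carbon to the sulfoxide oxygen (sila-Pummerer shift), the departing silanolate strips the second Me3Si group as hexamethyldisiloxane, and the 1,3-diaryl thiocarbonyl ylide 9 is released and trapped at once by the excess fumarate 8. The closest known reaction type is the [3+2] cycloaddition of the unsubstituted thiocarbonyl ylide, made the same way from bis(trimethylsilylmethyl) sulfoxide, with fumarates, maleates and chiral acrylamides; a ylide with an aryl group on each carbon combined with an ester-bound auxiliary on the alkene has not been shown. The thiolane ring closes intermolecularly by a concerted suprafacial π4s+π2s addition in which both new C–C bonds (C2–C3 and C4–C5, thiolane numbering) form in one event. C3 and C4 come out trans because the E geometry of 8 is carried over stereospecifically, and their absolute sense is set by the two menthyl groups, which make the two faces of the fumarate diastereotopic. C2 and C5 follow from the ylide geometry and the endo or exo approach, are expected as a mixture and do not matter, because both become CH2 in step 6. The step therefore needs facial selectivity and, beyond that, a cycloaddition that outruns 1,3-electrocyclisation of 9 to a thiirane and Pummerer-type collapse; the aryl groups stabilise the dipole, slow addition keeps it dilute, and the electron-poor alkene matches the electron-rich ylide. Since the two possible trans adducts are diastereomers and not enantiomers, modest induction can be made up by separation after step 6.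

Step 6
Reactants: 10 dimenthyl (3R,4R)-2,5-bis(3,4,5-trimethoxyphenyl)thiolane-3,4-dicarboxylate
Product: 11 dimenthyl (2R,3R)-2,3-bis(3,4,5-trimethoxybenzyl)succinate
Conditions: Raney Ni (W-2, washed neutral, excess), EtOH–THF, 60 °C; then crystallisation or chromatography
Reagents that add atoms: none
Why: Raney nickel desulfurisation; both benzylic C–S bonds are hydrogenolysed, which turns C2 and C5 of the thiolane into CH2 and erases their configuration, while C3 and C4 are not involved. Neutral catalyst should spare the ester α-centres; only two diastereomers remain at this stage, so 11 is separated here from its (2S,3S) isomer.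

Step 7
Reactants: 11 dimenthyl (2R,3R)-2,3-bis(3,4,5-trimethoxybenzyl)succinate
Product: 12 (2R,3R)-2,3-bis(3,4,5-trimethoxybenzyl)butane-1,4-diol
Conditions: LiAlH4 (excess), THF, 0 °C → reflux; Fieser work-up
Reagents that add atoms: none
Why: Hydride reduction of both esters to primary alcohols; heat is needed for the hindered menthyl esters, the α-centres are not enolised under these conditions, and menthol is recovered.

Step 8
Reactants: 12 (2R,3R)-2,3-bis(3,4,5-trimethoxybenzyl)butane-1,4-diol
Product: 14 (−)-cubebininolide [(3R,4R)-3,4-bis(3,4,5-trimethoxybenzyl)oxolan-2-one], via lactol 13 (not isolated)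
Conditions: TEMPO (0.2 equiv), PhI(OAc)2 (2.5 equiv), CH2Cl2, rt
Reagents that add atoms: none
Why: Oxoammonium-mediated oxidative lactonisation of a 1,4-diol; one primary alcohol is oxidised to the aldehyde, which closes onto the other hydroxyl to lactol 13, and this is oxidised to the lactone. The two hydroxymethyl groups of 12 are homotopic, so only one lactone can form, and the mild, nearly neutral conditions keep the trans C3/C4 relation.

## Compound list

1 | 3,4,5-trimethoxybenzyl chloride | COc1cc(CCl)cc(OC)c1OC | starting material
2 | bis(3,4,5-trimethoxybenzyl) sulfide | COc1cc(CSCc2cc(OC)c(OC)c(OC)c2)cc(OC)c1OC | intermediate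
3 | trimethyl[(3,4,5-trimethoxyphenyl)(3,4,5-trimethoxybenzylsulfanyl)methyl]silane (racemic monosilyl sulfide, not isolated) | COc1cc(CSC([Si](C)(C)C)c2cc(OC)c(OC)c(OC)c2)cc(OC)c1OC | intermediate
4 | bis[(3,4,5-trimethoxyphenyl)(trimethylsilyl)methyl] sulfide (diastereomer mixture) | COc1cc(cc(OC)c1OC)C([Si](C)(C)C)SC([Si](C)(C)C)c1cc(OC)c(OC)c(OC)c1 | intermediate
5 | bis[(3,4,5-trimethoxyphenyl)(trimethylsilyl)methyl] sulfoxide (stereoisomer mixture) | COc1cc(cc(OC)c1OC)C([Si](C)(C)C)S(=O)C([Si](C)(C)C)c1cc(OC)c(OC)c(OC)c1 | intermediate
6 | fumaryl chloride | O=C(Cl)/C=C/C(=O)Cl | starting material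
7 | menthol (one enantiomer; 7 and the menthyl groups of 8, 10 and 11 are drawn without stereodescriptors) | CC(C)C1CCC(C)CC1O | starting material
8 | dimenthyl fumarate | CC(C)C1CCC(C)CC1OC(=O)/C=C/C(=O)OC1CC(C)CCC1C(C)C | intermediate
9 | 1,3-bis(3,4,5-trimethoxyphenyl)thiocarbonyl ylide (not isolated) | COc1cc(cc(OC)c1OC)C=[S+][CH-]c1cc(OC)c(OC)c(OC)c1 | intermediate
10 | dimenthyl (3R,4R)-2,5-bis(3,4,5-trimethoxyphenyl)thiolane-3,4-dicarboxylate (C2 and C5 unassigned) | O=C(OC1CC(C)CCC1C(C)C)[C@@H]1C(c2cc(OC)c(OC)c(OC)c2)SC(c2cc(OC)c(OC)c(OC)c2)[C@H]1C(=O)OC1CC(C)CCC1C(C)C | intermediate
11 | dimenthyl (2R,3R)-2,3-bis(3,4,5-trimethoxybenzyl)succinate | CC(C)C1CCC(C)CC1OC(=O)[C@H](Cc1cc(OC)c(OC)c(OC)c1)[C@@H](Cc1cc(OC)c(OC)c(OC)c1)C(=O)OC1CC(C)CCC1C(C)C | intermediate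
12 | (2R,3R)-2,3-bis(3,4,5-trimethoxybenzyl)butane-1,4-diol | OC[C@H](Cc1cc(OC)c(OC)c(OC)c1)[C@@H](Cc1cc(OC)c(OC)c(OC)c1)CO | intermediate
13 | (3R,4R)-3,4-bis(3,4,5-trimethoxybenzyl)oxolan-2-ol (lactol, anomer mixture, not isolated) | COc1cc(C[C@H]2COC(O)[C@@H]2Cc2cc(OC)c(OC)c(OC)c2)cc(OC)c1OC | intermediate
14 | (−)-cubebininolide, (3R,4R)-3,4-bis(3,4,5-trimethoxybenzyl)oxolan-2-one | COc1cc(C[C@H]2COC(=O)[C@@H]2Cc2cc(OC)c(OC)c(OC)c2)cc(OC)c1OC | target

## Step count and risks

Total step count: 8. Longest linear sequence: 7 steps (steps 1, 2, 3, 5, 6, 7, 8); step 4 is a one-step branch.

**Step 5 (key step, carries the label "Proposed new method:").** Three processes may defeat it.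
- The silanolate may add back to the thionium carbon (ordinary Pummerer course) instead of removing the second silyl group, so that no ylide forms.
- The ylide may close to a thiirane by 1,3-electrocyclisation, or dimerise, faster than it adds to the hindered fumarate.
- Facial selection may be poor, because no Lewis acid fixes the ester conformation in a thermal reaction.

The fallback uses known enolate chemistry and no sulfur. It sets out from 1 and di-(−)-menthyl fumarate F7, made by acylating (−)-menthol with 6. Hydrogenation of F7 (H2, Pd/C, EtOAc) gives di-(−)-menthyl succinate F1. Its dilithium dienolate (LiTMP, THF, −78 °C) is alkylated with two molecules of 1 (DMPU, −78 → 0 °C), the established 2,3-dialkylation of succinate dienolates. The menthyl esters again make the stereoisomers diastereomeric, and the (2R,3R) isomer F8 is separated. The fallback rejoins the route at 12, by reduction of F8 as in step 7.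

**Step 2.** The second metalation may occur at the already silylated carbon and give geminal disilylation, or the α-lithio sulfide may undergo [1,2]-shift or ring metalation if trapping lags. The fallback places silicon on each benzylic carbon before sulfur joins them. It sets out from 1: α-lithiation with in-situ silylation (LiTMP, Me3SiCl, THF, −78 °C) gives [chloro(3,4,5-trimethoxyphenyl)methyl]trimethylsilane F2. Displacement of the chloride of two molecules by Na2S (0.5 equiv, EtOH–H2O), the same way the unsubstituted bis(silylmethyl) sulfide is made, returns to the route at 4.

**Step 3.** The silyl shift may start during oxidation or work-up and collapse along the Pummerer course under the influence of the carboxylic acid by-product, or oxidation may run on to the sulfone. The fallback introduces oxygen before silicon, so that no oxidant meets a silylated compound. It sets out from 2: NaIO4 (MeOH–H2O–CH2Cl2, 0 °C) gives the stable, silicon-free bis(3,4,5-trimethoxybenzyl) sulfoxide F3. Double C-silylation of its α-sulfinyl carbanions with internal quench (LiTMP, Me3SiCl, THF, −78 °C) then gives 5 as a cold solution that is transferred directly into step 5. The fallback rejoins at 5.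

**Step 6.** Residual alkali on the nickel may epimerise the ester α-centres and leak material into the meso series, or hydrogenolysis may stall after the first C–S bond. The fallback changes the order of events so that no enolisable centre is present during desulfurisation. It sets out from 10: LiAlH4 (THF, reflux) gives [(3R,4R)-2,5-bis(3,4,5-trimethoxyphenyl)thiolane-3,4-diyl]dimethanol F4. Raney Ni then removes sulfur, and the fallback rejoins at 12, where the separation from the (2S,3S) diol is carried out.

**Step 8.** Both primary alcohols may be oxidised before the lactol closes, or the hypervalent iodine oxidant may attack the electron-rich rings. The fallback reaches the lactone by reduction instead of oxidation. It sets out from 11: saponification (KOH, aq. EtOH, reflux, monitored for epimerisation) gives (2R,3R)-2,3-bis(3,4,5-trimethoxybenzyl)succinic acid F5. Dehydration with Ac2O gives (3R,4R)-3,4-bis(3,4,5-trimethoxybenzyl)oxolane-2,5-dione F6. NaBH4 (THF, 0 °C), then acid, reduces one of the two equivalent carbonyl groups, and the fallback rejoins at 14.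

## Further compounds

F1 | step 5 | di-(−)-menthyl succinate | CC(C)[C@@H]1CC[C@@H](C)C[C@H]1OC(=O)CCC(=O)O[C@@H]1C[C@H](C)CC[C@H]1C(C)C
F2 | step 2 | [chloro(3,4,5-trimethoxyphenyl)methyl]trimethylsilane (racemic) | COc1cc(C(Cl)[Si](C)(C)C)cc(OC)c1OC
F3 | step 3 | bis(3,4,5-trimethoxybenzyl) sulfoxide | COc1cc(CS(=O)Cc2cc(OC)c(OC)c(OC)c2)cc(OC)c1OC
F4 | step 6 | [(3R,4R)-2,5-bis(3,4,5-trimethoxyphenyl)thiolane-3,4-diyl]dimethanol (C2 and C5 unassigned) | OC[C@@H]1C(c2cc(OC)c(OC)c(OC)c2)SC(c2cc(OC)c(OC)c(OC)c2)[C@H]1CO
F5 | step 8 | (2R,3R)-2,3-bis(3,4,5-trimethoxybenzyl)succinic acid | OC(=O)[C@H](Cc1cc(OC)c(OC)c(OC)c1)[C@@H](Cc1cc(OC)c(OC)c(OC)c1)C(=O)O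
F6 | step 8 | (3R,4R)-3,4-bis(3,4,5-trimethoxybenzyl)oxolane-2,5-dione | O=C1[C@H](Cc2cc(OC)c(OC)c(OC)c2)[C@@H](Cc2cc(OC)c(OC)c(OC)c2)C(=O)O1
F7 | step 5 | di-(−)-menthyl fumarate | CC(C)[C@@H]1CC[C@@H](C)C[C@H]1OC(=O)/C=C/C(=O)O[C@@H]1C[C@H](C)CC[C@H]1C(C)C
F8 | step 5 | di-(−)-menthyl (2R,3R)-2,3-bis(3,4,5-trimethoxybenzyl)succinate | CC(C)[C@@H]1CC[C@@H](C)C[C@H]1OC(=O)[C@H](Cc1cc(OC)c(OC)c(OC)c1)[C@@H](Cc1cc(OC)c(OC)c(OC)c1)C(=O)O[C@@H]1C[C@H](C)CC[C@H]1C(C)C
A1 | alternative 1 | (2R,3R)-2,3-dimethyl-N1,N4-bis[2-(methylsulfanyl)phenyl]butanediamide | C[C@@H](C(=O)Nc1ccccc1SC)[C@@H](C)C(=O)Nc1ccccc1SC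
A2 | alternative 1 | 5-iodo-1,2,3-trimethoxybenzene | COc1cc(I)cc(OC)c1OC
A3 | alternative 1 | (2R,3R)-N1,N4-bis[2-(methylsulfanyl)phenyl]-2,3-bis(3,4,5-trimethoxybenzyl)butanediamide | COc1cc(C[C@@H](C(=O)Nc2ccccc2SC)[C@@H](Cc2cc(OC)c(OC)c(OC)c2)C(=O)Nc2ccccc2SC)cc(OC)c1OC
A4 | alternative 1 | palladium diacetate, Pd(OAc)2 | CC(=O)[O-].CC(=O)[O-].[Pd+2]
A5 | alternative 1 | silver acetate, AgOAc | CC(=O)[O-].[Ag+]
A6 | alternative 2 | methyl (1S,5R)-2-oxo-3-oxabicyclo[3.1.0]hexane-1-carboxylate | C1[C@H]2COC(=O)[C@@]12C(=O)OC
A7 | alternative 2 | 3,4,5-trimethoxyphenylmagnesium bromide | COc1cc([Mg]Br)cc(OC)c1OC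
A8 | alternative 2 | 3,4,5-trimethoxybenzyl bromide | COc1cc(CBr)cc(OC)c1OC
A9 | alternative 2 | methyl (3R,4R)-2-oxo-3,4-bis(3,4,5-trimethoxybenzyl)oxolane-3-carboxylate | COC(=O)[C@@]1(Cc2cc(OC)c(OC)c(OC)c2)[C@@H](Cc2cc(OC)c(OC)c(OC)c2)COC1=O
A10 | alternative 2 | copper iodide, CuI | [Cu+].[I-]
A11 | alternative 3 | (E)-1,4-bis(3,4,5-trimethoxyphenyl)but-2-ene | COc1cc(C/C=C/Cc2cc(OC)c(OC)c(OC)c2)cc(OC)c1OC
A12 | alternative 3 | carbon monoxide | [C-]#[O+]
A13 | alternative 3 | methanol | CO
A14 | alternative 3 | dimethyl (2R,3R)-2,3-bis(3,4,5-trimethoxybenzyl)succinate | COC(=O)[C@H](Cc1cc(OC)c(OC)c(OC)c1)[C@@H](Cc1cc(OC)c(OC)c(OC)c1)C(=O)OC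
A15 | alternative 3 | palladium bis(trifluoroacetate), Pd(O2CCF3)2 | [Pd+2].[O-]C(=O)C(F)(F)F.[O-]C(=O)C(F)(F)F
A16 | alternative 3 | 1,4-benzoquinone | O=C1C=CC(=O)C=C1
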